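## Retrosynthetic overview

1. Target ⇐ a 17-nor tetracyclic 11,15-diol: C17 and the C15 carbinol configuration are set last (oxidation, α-methylenation, Luche reduction, desilylation).
2. Rings C and D ⇐ one SmI2 cascade on a dialdehyde: ketyl–enoate bond C9–C11, then enolate aldol bond C8–C15. The symmetric CH2CH(CH2CHO)2 arm is desymmetrised, which fixes C8, C9, C11 and C13.
3. Dialdehyde ⇐ ozonolysis of a cyclopent-3-enylmethyl group, attached at C8 by Negishi coupling to an 8-bromo unsaturated spirolactone.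
4. Lactone ring ⇐ Ti(III) opening of a C10 spiro-epoxide, radical addition to ethyl propiolate (C10 quaternary centre), lactonisation.
5. Ring A ⇐ 4,4-dimethylcyclohexenone (CBS sets C1; silicon-tethered radical delivery sets C5). Ring order: A (bought) → lactone → C and D together.

Assumption: the target is taken exactly as drawn; stereocentres that are erased later (oxirane carbon of 9, Br-bearing carbons of 13, C15 of 22) are drawn as the expected major isomer.

Numbering in names of later intermediates is ent-kaurane numbering: C1–C5 and C10 form ring A; C6 is the CH2O on C5; C20 is the CH2O on C10; C7 is the lactone C=O; C8, C9, C11–C14 form ring C; C8, C13–C16 form ring D; C17 is the exocyclic CH2.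

## Route

Step 1
Reactants: 1 4,4-dimethylcyclohex-2-en-1-one
Product: 2 4,4-dimethyl-2-[(phenylsulfanyl)methyl]cyclohex-2-en-1-one
Conditions: 37% aq. CH2O, PhSH, Et3N, EtOH, 80 °C
Reagents that add atoms: formaldehyde C=O; benzenethiol Sc1ccccc1
Why: Kirk–Petrow α-(phenylthio)methylation (reversible thiolate conjugate addition, enolate hydroxymethylation, dehydration, SN2′ return of thiolate) puts the future C20 on the enone α-carbon as an allyl sulfide; no stereocentre is formed.

Step 2
Reactants: 2 4,4-dimethyl-2-[(phenylsulfanyl)methyl]cyclohex-2-en-1-one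
Product: 3 (1S)-4,4-dimethyl-2-[(phenylsulfanyl)methyl]cyclohex-2-en-1-ol
Conditions: (R)-Me-CBS (10 mol%), BH3·SMe2, THF, −20 °C
Reagents that add atoms: none
Why: Corey–Bakshi–Shibata reduction of a 2-substituted cyclohexenone, where the substituted alkenyl arm acts as the large group, so the (R)-catalyst delivers hydride to give the (1S)-carbinol (C1 of the target).

Step 3
Reactants: 3 (1S)-4,4-dimethyl-2-[(phenylsulfanyl)methyl]cyclohex-2-en-1-ol
Product: 4 (1S)-(bromomethyl)dimethylsilyl ether of 3
Conditions: BrCH2SiMe2Cl, Et3N, DMAP (cat.), CH2Cl2, 0 °C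
Reagents that add atoms: (bromomethyl)chlorodimethylsilane C[Si](C)(Cl)CBr
Why: Simple O-silylation installs the temporary silicon tether that carries the future C6; no stereocentre changes.

Step 4
Reactants: 4 (1S)-(bromomethyl)dimethylsilyl ether of 3
Product: 6 (1S,3R)-3-(hydroxymethyl)-4,4-dimethyl-2-methylidenecyclohexan-1-ol, via cyclic siloxane 5 (not isolated)
Conditions: Bu3SnH (slow addition), AIBN, PhH, 80 °C; then KF, KHCO3, 30% H2O2, THF/MeOH, 40 °C
Reagents that add atoms: hydrogen peroxide OO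
Why: Stork–Nishiyama silicon-tethered radical cyclisation closes 6-endo on the distal alkene carbon (the proximal carbon is fully substituted) from the face of the tethering oxygen, so C6 arrives cis to O1 and sets C5; the tertiary radical then expels PhS• (allyl sulfide addition–fragmentation) to give the exocyclic methylene, and Tamao oxidation frees both hydroxyls.

Step 5
Reactants: 6 (1S,3R)-3-(hydroxymethyl)-4,4-dimethyl-2-methylidenecyclohexan-1-ol
Product: 8 (1S,3R)-3-({[tert-butyl(dimethyl)silyl]oxy}methyl)-4,4-dimethyl-2-methylidenecyclohexyl acetate, via mono-TBS ether 7 (not isolated)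
Conditions: TBSCl, imidazole, CH2Cl2, 0 °C; then Ac2O, pyridine, DMAP, rt
Reagents that add atoms: tert-butyldimethylsilyl chloride CC(C)(C)[Si](C)(C)Cl; acetic anhydride CC(=O)OC(C)=O
Why: Sterically controlled silylation of the primary alcohol followed by acetylation of the secondary allylic alcohol installs the C1 acetate of the target while no other hydroxyl is present, so no late-stage differentiation is needed.

Step 6
Reactants: 8 (1S,3R)-3-({[tert-butyl(dimethyl)silyl]oxy}methyl)-4,4-dimethyl-2-methylidenecyclohexyl acetate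
Product: 9 C10 spiro-epoxide of 8
Conditions: mCPBA, NaHCO3, CH2Cl2, 0 °C
Reagents that add atoms: mCPBA OOC(=O)c1cccc(Cl)c1
Why: Prilezhaev epoxidation of the only alkene; the oxirane configuration is irrelevant because C10 becomes a planar radical in the next step.

Step 7
Reactants: 9 C10 spiro-epoxide of 8; 10 ethyl propiolate
Product: 12 Δ8-unsaturated spirolactone, via Z-hydroxy enoate 11 (not isolated)
Conditions: Cp2TiCl2 (cat.), Zn dust, 2,4,6-collidine·HCl, THF, rt; then CSA (cat.), 40 °C
Reagents that add atoms: none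
Why: Nugent–RajanBabu Ti(III) epoxide opening gives the tertiary C10 radical, which adds (Giese) to the alkynoate on the face anti to the cis OAc/CH2OTBS pair and the axial C4 methyl (C9 trans to both, setting C10); hydrogen transfer to the linear vinyl radical anti to the bulky group gives the Z-enoate, which lactonises with the C20 alkoxide.

Step 8
Reactants: 12 Δ8-unsaturated spirolactone
Product: 14 8-bromo-Δ8-spirolactone, via trans-dibromide 13 (not isolated)
Conditions: Br2, CH2Cl2, 0 °C to rt; then Et3N, 0 °C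
Reagents that add atoms: bromine BrBr
Why: Bromine addition followed by E2 loss of the acidic α-hydrogen and the β-bromide is the standard α-bromination of a 5,6-dihydropyran-2-one; acetate and silyl ether are inert and no stereocentre remains.

Step 9
Reactants: 15 cyclopent-3-ene-1-carboxylic acid
Product: 16 cyclopent-3-en-1-ylmethanol
Conditions: LiAlH4, THF, 0 °C to reflux
Reagents that add atoms: none
Why: Hydride reduction of a carboxylic acid to the primary alcohol; the isolated alkene is untouched.

Step 10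
Reactants: 16 cyclopent-3-en-1-ylmethanol
Product: 17 4-(iodomethyl)cyclopent-1-ene
Conditions: I2, PPh3, imidazole, CH2Cl2, 0 °C
Reagents that add atoms: iodine II
Why: Appel iodination of an unhindered primary alcohol.

Step 11
Reactants: 17 4-(iodomethyl)cyclopent-1-ene; 14 8-bromo-Δ8-spirolactone
Product: 19 8-(cyclopent-3-en-1-ylmethyl)-Δ8-spirolactone, via alkylzinc iodide 18 (not isolated)
Conditions: Zn dust, LiCl, THF, 40 °C; then 14, PdCl2(dppf) (5 mol%), THF, 50 °C
Reagents that add atoms: none
Why: Negishi sp2–sp3 coupling of an α-bromo enoate with a primary alkylzinc; the bidentate ligand suppresses β-hydride elimination and the achiral side chain carries no stereocentre.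

Step 12
Reactants: 19 8-(cyclopent-3-en-1-ylmethyl)-Δ8-spirolactone
Product: 20 dialdehyde (8-[4-oxo-2-(2-oxoethyl)butyl]-Δ8-spirolactone)
Conditions: O3, CH2Cl2/MeOH 9:1, −78 °C (Sudan Red endpoint); Me2S, −78 °C to rt
Reagents that add atoms: ozone [O-][O+]=O
Why: Ozonolysis is selective for the electron-rich cis-disubstituted cyclopentene over the electron-poor, hindered trisubstituted enoate and reveals the two equivalent CH2CHO arms.

Step 13
Reactants: 20 dialdehyde
Product: 22 17-nor 11,15-diol, via samarium enolate 21 (not isolated)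
Conditions: SmI2 (2.3 equiv, 0.1 M, slow addition), THF, −78 °C; then aq. NH4Cl
Reagents that add atoms: none
Why: Proposed new method: one-electron reduction of either aldehyde gives a ketyl that adds 6-endo to C9 through an all-equatorial chair (C10, O–Sm and the unreacted CH2CHO arm equatorial, attack on the lactone face flanked by the smaller C1 side), so the choice between the diastereotopic arms fixes C13 together with C9 and C11; a second electron gives the Sm(III) lactone enolate, which after ring flip is captured on its H9 face by the now axial aldehyde arm in a 5-exo aldol that forms the C8 quaternary centre and ring D (the C15 carbinol is erased in step 14); the closest known reaction type is the SmI2 ketyl–olefin cyclisation/aldol cascade of dialdehydes bearing an unsaturated lactone, and slow addition of SmI2 is used to hold back pinacol coupling of the 1,5-dialdehyde.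

Step 14
Reactants: 22 17-nor 11,15-diol
Product: 23 17-nor 11-hydroxy-15-ketone
Conditions: TEMPO (cat.), KBr, NaOCl, NaHCO3, CH2Cl2/H2O, 0 °C
Reagents that add atoms: none
Why: Anelli oxoammonium oxidation is strongly steric: the C15 cyclopentanol next to a quaternary carbon (like a steroid 17-OH) is oxidised, while the axial C11-OH, 1,3-diaxial to the two-carbon bridge (like a steroid 11β-OH), is left alone.

Step 15
Reactants: 23 17-nor 11-hydroxy-15-ketone
Product: 24 15-oxo-16-ene (exocyclic enone)
Conditions: (CH2O)n, N-methylanilinium trifluoroacetate, THF, 65 °C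
Reagents that add atoms: formaldehyde (as paraformaldehyde) C=O
Why: Mannich-type α-methylenation under Gras conditions (as for 16-methylene-17-keto steroids) can only occur at C16 because C8 is quaternary; esters, lactone and the free C11-OH tolerate the weakly acidic medium.

Step 16
Reactants: 24 15-oxo-16-ene (exocyclic enone)
Product: 25 6-O-TBS ether of the target
Conditions: NaBH4, CeCl3·7H2O, MeOH, −78 °C
Reagents that add atoms: none
Why: Luche 1,2-reduction delivers hydride to the exo face of the bicyclo[3.2.1]octenone (the side of the one-carbon bridge C14), which places the C15-OH endo, syn to the C9–C11–C12 bridge and the 11-OH as in the target; lactone and acetate are not reduced.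

Step 17
Reactants: 25 6-O-TBS ether of the target
Product: 26 CNP0210922.1
Conditions: HF·pyridine, THF/pyridine, 0 °C to rt
Reagents that add atoms: none
Why: Fluoride cleavage of the primary silyl ether is the only deprotection; acetate, lactone and allylic alcohol survive buffered HF.

## Compound list

1 | 4,4-dimethylcyclohex-2-en-1-one | CC1(C)CCC(=O)C=C1 | starting material
2 | 4,4-dimethyl-2-[(phenylsulfanyl)methyl]cyclohex-2-en-1-one | CC1(C)CCC(=O)C(CSc2ccccc2)=C1 | intermediate
3 | (1S)-4,4-dimethyl-2-[(phenylsulfanyl)methyl]cyclohex-2-en-1-ol | CC1(C)CC[C@H](O)C(CSc2ccccc2)=C1 | intermediate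
4 | (1S)-1-{[(bromomethyl)dimethylsilyl]oxy}-4,4-dimethyl-2-[(phenylsulfanyl)methyl]cyclohex-2-ene | CC1(C)CC[C@H](O[Si](C)(C)CBr)C(CSc2ccccc2)=C1 | intermediate
5 | cis-fused cyclic siloxane (O1–SiMe2–CH2–C5 six-membered ring on the 2-methylidenecyclohexane) | C=C1[C@@H]2CCC(C)(C)[C@H]1C[Si](C)(C)O2 | intermediate
6 | (1S,3R)-3-(hydroxymethyl)-4,4-dimethyl-2-methylidenecyclohexan-1-ol | C=C1[C@@H](O)CCC(C)(C)[C@H]1CO | intermediate
7 | (1S,3R)-3-({[tert-butyl(dimethyl)silyl]oxy}methyl)-4,4-dimethyl-2-methylidenecyclohexan-1-ol | C=C1[C@@H](O)CCC(C)(C)[C@H]1CO[Si](C)(C)C(C)(C)C | intermediate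
8 | (1S,3R)-3-({[tert-butyl(dimethyl)silyl]oxy}methyl)-4,4-dimethyl-2-methylidenecyclohexyl acetate | C=C1[C@@H](OC(C)=O)CCC(C)(C)[C@H]1CO[Si](C)(C)C(C)(C)C | intermediate
9 | spiro-epoxide of 8 (C10–C20 oxirane; oxirane O anti to OAc and CH2OTBS) | C1O[C@@]12[C@@H](OC(C)=O)CCC(C)(C)[C@H]2CO[Si](C)(C)C(C)(C)C | intermediate
10 | ethyl propiolate | C#CC(=O)OCC | starting material
11 | Z-hydroxy enoate (C10 bears CH2OH and the Z-CH=CH–CO2Et arm; C9 trans to OAc and CH2OTBS) | CCOC(=O)/C=C\[C@]1(CO)[C@@H](OC(C)=O)CCC(C)(C)[C@H]1CO[Si](C)(C)C(C)(C)C | intermediate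
12 | Δ8-unsaturated spiro δ-lactone (7,20-olide; 1-OAc; 6-OTBS) | O=C1OC[C@@]2(C=C1)[C@@H](OC(C)=O)CCC(C)(C)[C@H]2CO[Si](C)(C)C(C)(C)C | intermediate
13 | trans-8,9-dibromo spirolactone | O=C1OC[C@@]2([C@@H](Br)[C@@H]1Br)[C@@H](OC(C)=O)CCC(C)(C)[C@H]2CO[Si](C)(C)C(C)(C)C | intermediate
14 | 8-bromo-Δ8-spirolactone | O=C1OC[C@@]2(C=C1Br)[C@@H](OC(C)=O)CCC(C)(C)[C@H]2CO[Si](C)(C)C(C)(C)C | intermediate
15 | cyclopent-3-ene-1-carboxylic acid | OC(=O)C1CC=CC1 | starting material
16 | cyclopent-3-en-1-ylmethanol | OCC1CC=CC1 | intermediate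
17 | 4-(iodomethyl)cyclopent-1-ene | ICC1CC=CC1 | intermediate
18 | (cyclopent-3-en-1-ylmethyl)zinc iodide | I[Zn]CC1CC=CC1 | intermediate
19 | 8-(cyclopent-3-en-1-ylmethyl)-Δ8-spirolactone | O=C1OC[C@@]2(C=C1CC3CC=CC3)[C@@H](OC(C)=O)CCC(C)(C)[C@H]2CO[Si](C)(C)C(C)(C)C | intermediate
20 | dialdehyde: 8-[4-oxo-2-(2-oxoethyl)butyl]-Δ8-spirolactone | O=C1OC[C@@]2(C=C1CC(CC=O)CC=O)[C@@H](OC(C)=O)CCC(C)(C)[C@H]2CO[Si](C)(C)C(C)(C)C | intermediate
21 | samarium(III) lactone enolate with ring C closed (C11–OSmI2, pendant CH2CHO on C13) | O=CC[C@@H]1C[C@H](O[Sm](I)I)[C@@H]2C(C1)=C(O[Sm](I)I)OC[C@]23[C@@H](OC(C)=O)CCC(C)(C)[C@H]3CO[Si](C)(C)C(C)(C)C | intermediate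
22 | 17-nor tetracyclic diol: 1-OAc, 6-OTBS, 11-OH (syn to the C15–C16 bridge), 15-OH (exo), 7,20-olide | C1[C@@H]2C[C@H](O)[C@@H]3[C@](C2)(C(=O)OC[C@]32[C@@H](OC(C)=O)CCC(C)(C)[C@H]2CO[Si](C)(C)C(C)(C)C)[C@H]1O | intermediate
23 | 17-nor 11-hydroxy-15-ketone (1-OAc, 6-OTBS, 7,20-olide) | C1[C@@H]2C[C@H](O)[C@@H]3[C@](C2)(C(=O)OC[C@]32[C@@H](OC(C)=O)CCC(C)(C)[C@H]2CO[Si](C)(C)C(C)(C)C)C1=O | intermediate
24 | 11-hydroxy-15-oxo-16-ene (1-OAc, 6-OTBS, 7,20-olide) | C=C1[C@@H]2C[C@H](O)[C@@H]3[C@](C2)(C(=O)OC[C@]32[C@@H](OC(C)=O)CCC(C)(C)[C@H]2CO[Si](C)(C)C(C)(C)C)C1=O | intermediate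
25 | 6-O-TBS ether of the target (15-OH endo) | C=C1[C@@H]2C[C@H](O)[C@@H]3[C@](C2)(C(=O)OC[C@]32[C@@H](OC(C)=O)CCC(C)(C)[C@H]2CO[Si](C)(C)C(C)(C)C)[C@@H]1O | intermediate
26 | CNP0210922.1: 1-acetoxy-6,11,15-trihydroxy-6,7-seco-ent-kaur-16-en-7,20-olide | C=C1[C@@H]2C[C@H](O)[C@@H]3[C@](C2)(C(=O)OC[C@]32[C@@H](OC(C)=O)CCC(C)(C)[C@H]2CO)[C@@H]1O | target

## Totals and risks

Total step count: 17. Longest linear sequence: 15 (steps 1–8 and 11–17); the side chain takes 2 steps (9–10).

Most likely to fail:

Step 13 (SmI2 cascade). The main danger is Sm-templated pinacol coupling of the 1,5-dialdehyde, or poor selection between the two arms. The fallback sets out from 20 and comes back at 22. It replaces the electron-transfer cascade by a neutral tin-ketyl radical chain: Bu3SnH (slow addition) and AIBN in benzene at 80 °C add Bu3Sn• to one aldehyde oxygen; the O-stannyl ketyl closes 6-endo on C9; the α-lactone radical, which is not reduced to an enolate in this manifold, closes 5-exo on the second aldehyde carbon; the alkoxy radical is quenched by Bu3SnH. This gives the 11-O-tributylstannyl ether F1, and aqueous KF removes tin to give 22. No two-electron pinacol pathway exists under these conditions.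

Step 7 (Ti(III) addition to the alkynoate). The risks are the fate of the vinyl radical and the E/Z ratio, since only the Z-enoate lactonises. The fallback sets out from 6 and comes back at 12, using an acrylate acceptor and enolate-based desaturation, which requires a base-stable group on O1. Diol 6 is silylated to 7 as in step 5 and then protected with 4-methoxybenzyl trichloroacetimidate (cat. CSA) to give the PMB ether F2. mCPBA gives the spiro-epoxide F3. Cp2TiCl2/Zn/collidine·HCl with 2,2,2-trifluoroethyl acrylate gives the saturated spirolactone F4 with the same C10 configuration. LDA then PhSeBr gives the α-phenylselanyl lactone F5, and H2O2 causes selenoxide elimination to the unsaturated lactone F6. DDQ frees the C1 alcohol F7, and Ac2O/DMAP gives 12.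

Step 14 (oxidation of C15-OH in the presence of C11-OH). If the axial C11-OH is also oxidised, the fallback sets out from 22 and comes back at 23 by protecting-group differentiation. Exhaustive silylation (TMSOTf, 2,6-lutidine) gives the bis-TMS ether F8. Citric acid in MeOH at 0 °C cleaves only the exposed C15 silyl ether to give the 11-O-TMS 15-alcohol F9. Dess–Martin periodinane gives the 11-O-TMS 15-ketone F10, and PPTS in MeOH removes the remaining TMS group to give 23.

## Further compounds

F1 | step 13 | 11-O-tributylstannyl ether of 22 | C1[C@@H]2C[C@H](O[Sn](CCCC)(CCCC)CCCC)[C@@H]3[C@](C2)(C(=O)OC[C@]32[C@@H](OC(C)=O)CCC(C)(C)[C@H]2CO[Si](C)(C)C(C)(C)C)[C@H]1O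
F2 | step 7 | 1-O-PMB 6-O-TBS methylidenecyclohexane (PMB analogue of 8) | C=C1[C@@H](OCc2ccc(OC)cc2)CCC(C)(C)[C@H]1CO[Si](C)(C)C(C)(C)C
F3 | step 7 | spiro-epoxide of F2 | C1O[C@@]12[C@@H](OCc3ccc(OC)cc3)CCC(C)(C)[C@H]2CO[Si](C)(C)C(C)(C)C
F4 | step 7 | saturated spirolactone (1-OPMB, 6-OTBS, 7,20-olide) | O=C1OC[C@@]2(CC1)[C@@H](OCc3ccc(OC)cc3)CCC(C)(C)[C@H]2CO[Si](C)(C)C(C)(C)C
F5 | step 7 | 8-phenylselanyl spirolactone (C8 epimers) | O=C1OC[C@@]2(CC1[Se]c3ccccc3)[C@@H](OCc4ccc(OC)cc4)CCC(C)(C)[C@H]2CO[Si](C)(C)C(C)(C)C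
F6 | step 7 | Δ8-unsaturated spirolactone with 1-OPMB | O=C1OC[C@@]2(C=C1)[C@@H](OCc3ccc(OC)cc3)CCC(C)(C)[C@H]2CO[Si](C)(C)C(C)(C)C
F7 | step 7 | Δ8-unsaturated spirolactone with free 1-OH | O=C1OC[C@@]2(C=C1)[C@@H](O)CCC(C)(C)[C@H]2CO[Si](C)(C)C(C)(C)C
F8 | step 14 | 11,15-bis-O-TMS ether of 22 | C1[C@@H]2C[C@H](O[Si](C)(C)C)[C@@H]3[C@](C2)(C(=O)OC[C@]32[C@@H](OC(C)=O)CCC(C)(C)[C@H]2CO[Si](C)(C)C(C)(C)C)[C@H]1O[Si](C)(C)C
F9 | step 14 | 11-O-TMS ether of 22 (free 15-OH) | C1[C@@H]2C[C@H](O[Si](C)(C)C)[C@@H]3[C@](C2)(C(=O)OC[C@]32[C@@H](OC(C)=O)CCC(C)(C)[C@H]2CO[Si](C)(C)C(C)(C)C)[C@H]1O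
F10 | step 14 | 11-O-TMS ether of 23 | C1[C@@H]2C[C@H](O[Si](C)(C)C)[C@@H]3[C@](C2)(C(=O)OC[C@]32[C@@H](OC(C)=O)CCC(C)(C)[C@H]2CO[Si](C)(C)C(C)(C)C)C1=O
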